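## Analysis of the target

The target 25 is a caffeic acid tetramer built on a 1,2-dihydronaphthalene. Ring A (C4a, C5–C8, C8a) is aromatic and carries hydroxyls at C7 and C8; ring B holds C1 (sp3, carboxyl-bearing), C2 (sp3, 3,4-dihydroxyphenyl-bearing) and the C3=C4 enoate. Both carboxyls are esterified with methyl 3-(3,4-dihydroxyphenyl)lactate. There are four stereocentres. C1 and C2 are both (S), which places the C1 ester and the C2 aryl group on the same face (1,2-cis). The lactate on the C3 carboxyl is (S) and the lactate on the C1 carboxyl is (R), so the two carboxyls must be told apart and esterified with opposite stereochemical outcome. The sensitive points are the four catechols (oxidation), the four esters of three kinds (no saponification is possible) and the ease of aromatisation of ring B. The most delicate is C1–H, which is benzylic and alpha to an ester. Its epimerisation would lead to the trans isomer, expected to be the more stable one, since in the cis compound either the aryl group is pressed against the C3 ester or the C1 ester against O8. The synthesis therefore has to create C1 late and under non-basic conditions, next to the peri oxygen O8. The strategy rests on C2: it bears only hydrogen and an aryl group and sits between C1 and C3, both of which carry carboxyl groups. C2 can thus be brought in as an aldehyde carbon that is attacked twice, once by C3 as a β-ketoester carbon (with C4 temporarily a ketone) and once by C1 as a malonate carbon attached to ring A.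

## Retrosynthetic reasoning

**25 ⇒ 24.** All eight phenols are unmasked last, because free catechols tolerate neither oxidants nor bases. Benzyl ethers are chosen because they survive every earlier step. They are removed by a Lewis acid with a cation trap and not by hydrogenolysis, which would threaten the C3=C4 bond.

**24 ⇒ 23 + 20.** The O–C bond between the C1 carboxyl oxygen and the lactate carbon is cut. Forming it by Mitsunobu alkylation of the carboxylate has two gains. The acid 23 is never turned into an acylating agent, so C1 cannot epimerise through a ketene or enol. The inversion at the lactate carbon also turns the (S)-alcohol 20 into the (R)-ester, so one alcohol serves both side chains.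

**23 ⇒ 22 ⇒ 21.** The C1–H bond is traced back to a C1–CO2H bond. In 21 C1 is a quaternary malonate carbon that cannot epimerise. The C1 stereocentre appears only when the diacid 22 loses CO2 and the resulting enediol is protonated on the face away from the C2 aryl group, which gives the cis acid.

**21 ⇒ 16 + 20.** The acyl–oxygen bond of the C3 ester is cut. Ordinary acylation of 20 by the unsaturated acid 16 keeps the (S) configuration. It is done while C1 is still quaternary, so the basic acylation catalyst meets no labile centre.

**16 ⇒ 15 ⇒ 13 ⇒ 12.** The C3=C4 double bond is derived from a C4 carbonyl group. The oxygen at C4 is the activating group that made C3 nucleophilic; it is removed by hydride reduction and dehydration. The allyl ester at C3 is orthogonal to the tert-butyl esters at C1, which is what allows the two carboxyls to be addressed separately.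

**12 ⇒ 11 ⇒ 9 + 10 (key disconnection).** The bonds C2–C3 and C1–C2 are cut, and C2 becomes the carbonyl carbon of aldehyde 10. In the forward direction C3 of β-ketoester 9 condenses with 10, and the malonate carbon C1 on the neighbouring ring A position adds to the new arylidene carbon. This closes ring B, forms two skeletal bonds and sets C2 under catalyst control. The cut is made here because it removes the only stereocentre that has to come from a catalyst, and it leaves two achiral, easily made pieces.

**9 ⇒ 8 ⇒ 6 + 7.** The C3–C4 bond is cut. The benzoic acid 6 is activated as imidazolide 8 and acylates the magnesium salt of half-ester 7 with loss of CO2. The conditions are neutral and leave the tert-butyl esters intact.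

**6 ⇒ 4 + 5.** The aryl–carbon bond C8a–C1 is cut. The bromine in 4 lies between the carboxyl and O8. A carboxylate-directed copper coupling (Hurtley reaction) with malonate 5 is the one classical arylation that uses exactly this ortho relationship.

**4 ⇒ 3 ⇒ 2 ⇒ 1.** These are functional group changes on commercial 1, whose bromine already sits between the formyl group and the oxygen: aldehyde oxidation, benzylation and demethylation.

**20 ⇒ 19 ⇒ 18 ⇒ 17.** The side-chain alcohol comes from L-DOPA 17 by diazotisation with retention, esterification and phenol benzylation.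

## Alternatives that were turned down

**Alternative 1:** Rhodium-catalysed carbon–carbon activation of a benzocyclobutenone.
- Disconnection: C8a–C1 and C3–C2 are cut and the C1 carboxyl is tied to O8 as a lactone. The substrate A1 is a benzocyclobutenone whose O8 carries a (Z)-3,4-bis(benzyloxy)cinnamoyl group.
- Forward key step: [Rh(cod)Cl]2 with one enantiomer of DTBM-SEGPHOS inserts monovalent rhodium into the acyl–aryl bond (C3–C8a). The rhodacycle adds across the cinnamate double bond and reductive elimination gives the tricyclic keto lactone A2.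
- For it: syn addition to a Z-olefin produces the cis relation of C1 and C2 by mechanism, and one catalyst sets both centres. The C1 carboxyl is distinguished from the start. On the stereochemical problem of C1 this plan is stronger than the chosen one.
- Against it: A2 lacks the C3 carboxyl. It would have to be added by enolisation of the ketone towards C4 and carbonylation, while C2–H is also alpha to the ketone and benzylic. The C1–H of the benzofuranone-type lactone is very acidic, and the lactone would have to be opened by a hindered secondary alkoxide, so the cis relation is unlikely to survive. This insertion is established for ether-tethered, lightly substituted olefins. A 1,2-disubstituted, electron-poor cinnamate on an ester tether invites Z to E isomerisation and decarbonylation.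
- Comparison: the chosen route carries the C3 carboxyl from the beginning, keeps C1 quaternary until two steps before the end and differentiates the carboxyls by orthogonal esters. Alternative 1 is no shorter once the carboxyl is added and the lactone opened.

**Alternative 2:** Rhodium carbenoid C–H insertion.
- Disconnection: only C1–C2 is cut. The substrate A3 is an aryldiazoacetate (trichloroethyl ester) at C8a, whose ring A also carries the (E)-enoate with the C3 (S)-lactate ester and a C2 methylene bearing the aryl group.
- Forward key step: dirhodium tetrakis[N-phthaloyl-tert-leucinate], Rh2(PTTL)4, a divalent rhodium carboxylate of the enantiomeric series that leads to the (1S,2S) product, forms the donor/acceptor carbenoid at C1. It inserts into the benzylic and allylic C2–H bond and gives the silyl-protected core A4.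
- For it: it is the most direct endgame. The C3=C4 bond, the C3 lactate and the oxidation level are in place, and C1 and C2 are set together. Catalysts of this type give cis products in the related five-membered ring insertions, and the trichloroethyl ester is orthogonal. It is stronger than the chosen route on step economy after the ring closure.
- Against it: the ring closure is a six-membered (1,6) insertion, less favoured and less studied than the 1,5 mode, so the cis preference cannot be carried over. The carbenoid sits beside electron-rich catechol ethers, which invite Buchner-type addition. The catalyst must override the resident lactate centre. Substrate A3 needs a trisubstituted enoate of defined geometry and a diazo transfer onto an arylacetate hemmed in by two ortho groups. A wrong C1 configuration cannot be corrected.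
- Comparison: the chosen strategy separates the two stereochemical problems: C2 by a catalyst in a polar manifold, C1 by substrate-controlled protonation. It pays for this with the reduction, dehydration and ester exchange steps.

**Alternative 3:** Rhodium-catalysed arylative annulation.
- Disconnection: C4a–C4 and C3–C2 are cut. Ring A arrives as the arylboronate A5, which carries the tert-butyl α-aryl acrylate (C1=C2) in the ortho position. C3 and C4 arrive as the propiolate A6 of the (S)-lactate.
- Forward key step: [Rh(C2H4)2Cl]2 with a chiral diene transfers the aryl group from boron to monovalent rhodium. Arylrhodation of A6 puts the aryl group on C4 and rhodium on C3. The alkenylrhodium adds to C2 of the acrylate, and protonation of the rhodium enolate at C1 gives A7.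
- For it: it is the most convergent plan. Three of the four C9 units are joined in one step at the final oxidation level with the C3 ester already in place, and C2 is catalyst-controlled as in the chosen route. It is clearly stronger on step count.
- Against it: the acceptor is a trisubstituted α,β-diaryl acrylate, a poor partner for conjugate addition of an alkenylrhodium, which can instead be protonated or undergo a 1,4-rhodium shift onto ring A. C1 is formed by protonation of a rhodium enolate in the basic, protic medium that boron-to-rhodium transfer requires, with no bias towards cis and with the new C1–H exposed to base. The boronate A5 is congested around C8a.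
- Comparison: the chosen route uses a doubly activated arylidene ketoester as acceptor and sets C1 under weakly basic conditions on a carboxylate, two steps before the end. It accepts a longer sequence for this.

Key step: step 6

Assumption: the facial sense of the squaramide-catalysed closure cannot be assigned with certainty by analogy. The quinine-derived catalyst is written, and its quinidine-derived pseudoenantiomer takes its place if the (2R) product results. Monoallyl malonate 7 is taken as a purchased reagent.

## Route

Step 1
Reactants: 1 2-bromo-3-hydroxy-4-methoxybenzaldehyde (2-bromoisovanillin)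
Product: 2 2-bromo-3,4-dihydroxybenzaldehyde
Conditions: BBr3, CH2Cl2, −78 °C → rt; then H2O
Reagents that add atoms: none
Why: Lewis-acid ether cleavage: BBr3 binds the methoxy oxygen and bromide removes the methyl group by SN2; aldehyde and aryl bromide are inert, and the free catechol lets both ring A oxygens carry the same benzyl group.

Step 2
Reactants: 2 2-bromo-3,4-dihydroxybenzaldehyde
Product: 3 3,4-bis(benzyloxy)-2-bromobenzaldehyde
Conditions: BnBr, K2CO3, DMF, 60 °C
Reagents that add atoms: benzyl bromide BrCc1ccccc1
Why: Williamson ether synthesis: both phenoxides are alkylated, the one next to bromine included, since DMF at 60 °C suffices for a hindered phenoxide and a primary benzylic halide.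

Step 3
Reactants: 3 3,4-bis(benzyloxy)-2-bromobenzaldehyde
Product: 4 3,4-bis(benzyloxy)-2-bromobenzoic acid
Conditions: NaClO2, NaH2PO4, 2-methyl-2-butene, t-BuOH/H2O, rt
Reagents that add atoms: sodium chlorite [Na+].[O-]Cl=O
Why: Pinnick oxidation: chlorous acid adds to the aldehyde and fragments to the acid, while 2-methyl-2-butene traps HOCl so that the electron-rich ring and the benzyl ethers are not chlorinated.

Step 4
Reactants: 4 3,4-bis(benzyloxy)-2-bromobenzoic acid; 5 di-tert-butyl malonate
Product: 6 3,4-bis(benzyloxy)-2-[bis(tert-butoxycarbonyl)methyl]benzoic acid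
Conditions: NaH, CuBr (10 mol %), dioxane, 80 °C; then cold 1 M HCl to pH 3
Reagents that add atoms: none
Why: Hurtley reaction: the ortho carboxylate binds monovalent copper and directs it into the neighbouring C–Br bond, and the sodium malonate is then coupled to the aryl carbon (C8a–C1); this carboxylate-directed path is what lets a bromide between two ortho substituents react, and tert-butyl esters withstand the base and the brief cold acid.

Step 5
Reactants: 6 3,4-bis(benzyloxy)-2-[bis(tert-butoxycarbonyl)methyl]benzoic acid; 7 monoallyl malonate (3-(allyloxy)-3-oxopropanoic acid)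
Product: 9 allyl 3-{3,4-bis(benzyloxy)-2-[bis(tert-butoxycarbonyl)methyl]phenyl}-3-oxopropanoate, via acyl imidazolide 8 (not isolated)
Conditions: CDI, THF, rt; then 7, MgCl2, Et3N, THF, rt → 45 °C; then cold 1 M HCl
Reagents that add atoms: none
Why: Decarboxylative Claisen condensation of a magnesium malonate half-ester with an acyl imidazolide: 8 acylates the chelated magnesium enolate of 7 and the adduct loses CO2 to give the β-ketoester (C3–C4 bond) under near-neutral conditions; if the ortho malonate enol closes onto 8, the resulting enol lactone is still an acylating agent for the magnesium malonate and leads to the same product.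

Step 6
Reactants: 9 allyl 3-{3,4-bis(benzyloxy)-2-[bis(tert-butoxycarbonyl)methyl]phenyl}-3-oxopropanoate; 10 3,4-bis(benzyloxy)benzaldehyde
Product: 12 3-allyl 1,1-di-tert-butyl (2S)-7,8-bis(benzyloxy)-2-[3,4-bis(benzyloxy)phenyl]-4-hydroxy-1,2-dihydronaphthalene-1,1,3-tricarboxylate (enol form of the 4-tetralone), via arylidene ketoester 11 (not isolated)
Conditions: piperidinium acetate (10 mol %), 3-{[3,5-bis(trifluoromethyl)phenyl]amino}-4-{[(8α,9S)-6′-methoxycinchonan-9-yl]amino}cyclobut-3-ene-1,2-dione (quinine-derived squaramide, 10 mol %), 4 Å molecular sieves, toluene, rt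
Reagents that add atoms: none
Why: Proposed new method: piperidine and aldehyde 10 form an iminium ion that the enol of the β-ketoester carbon C3 attacks, and loss of piperidine gives arylidene ketoester 11 (Knoevenagel condensation); the squaramide N–H bonds then hold the 1,3-dicarbonyl unit of 11 while the quinuclidine nitrogen removes the ring A malonate proton, and the carbanion C1 adds to the arylidene carbon C2 (intramolecular Michael addition), the closest known reaction types being the amine–thiourea-catalysed 6-endo oxa-Michael closure of ortho-hydroxyaryl alkylidene β-ketoesters to flavanones and the squaramide-catalysed intermolecular Michael addition of malonates to enones. Ring B closes in the 6-endo-trig mode, both carbons of the C2=C3 bond ending up in the ring. The only new stereocentre, C2, is controlled by the catalyst, which decides the face of the arylidene carbon that the malonate attacks; C1 becomes quaternary and carries no stereochemical information. Chemoselectivity comes from the substrate: the malonate carbon has a single hydrogen and cannot condense with 10, the tert-butyl esters are too hindered for Claisen attack by the C3 enolate, and the aldehyde can be taken up only at C3. The geometry of 11 need not be controlled, because its E and Z isomers interconvert by reversible amine addition. The adduct tautomerises to the hydrogen-bonded, aryl-conjugated enol 12, which withdraws the enolate needed for retro-Michael opening and so protects the configuration at C2.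

Step 7
Reactants: 12 3-allyl 1,1-di-tert-butyl (2S)-7,8-bis(benzyloxy)-2-[3,4-bis(benzyloxy)phenyl]-4-hydroxy-1,2-dihydronaphthalene-1,1,3-tricarboxylate
Product: 13 3-allyl 1,1-di-tert-butyl (2R)-7,8-bis(benzyloxy)-2-[3,4-bis(benzyloxy)phenyl]-4-hydroxy-1,2,3,4-tetrahydronaphthalene-1,1,3-tricarboxylate (mixture of C3/C4 diastereomers; C2 spatially unchanged)
Conditions: NaBH4, CeCl3·7H2O, MeOH/THF, −20 °C
Reagents that add atoms: none
Why: Luche reduction: CeCl3 activates the carbonyl of the keto tautomer and keeps the medium only weakly basic, so hydride should add to C4 faster than the enolate can open by retro-Michael reaction; allyl and tert-butyl esters are not reduced at −20 °C, and the new C3 and C4 centres disappear in step 8.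

Step 8
Reactants: 13 3-allyl 1,1-di-tert-butyl (2R)-7,8-bis(benzyloxy)-2-[3,4-bis(benzyloxy)phenyl]-4-hydroxy-1,2,3,4-tetrahydronaphthalene-1,1,3-tricarboxylate
Product: 15 3-allyl 1,1-di-tert-butyl (2S)-7,8-bis(benzyloxy)-2-[3,4-bis(benzyloxy)phenyl]-1,2-dihydronaphthalene-1,1,3-tricarboxylate, via C4 mesylate 14 (not isolated)
Conditions: MsCl, Et3N, CH2Cl2, 0 °C; then DBU, rt
Reagents that add atoms: none
Why: Mesylation and elimination: the C4 mesylate is benzylic and para to O7, and C3–H is alpha to the ester, so loss of methanesulfonate (E1 or E1cB) can only give the C3=C4 enoate conjugated with ring A; both diastereomers of 13 converge and C2 is not acidic enough to be touched.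

Step 9
Reactants: 15 3-allyl 1,1-di-tert-butyl (2S)-7,8-bis(benzyloxy)-2-[3,4-bis(benzyloxy)phenyl]-1,2-dihydronaphthalene-1,1,3-tricarboxylate
Product: 16 (2S)-7,8-bis(benzyloxy)-2-[3,4-bis(benzyloxy)phenyl]-1,1-bis(tert-butoxycarbonyl)-1,2-dihydronaphthalene-3-carboxylic acid
Conditions: Pd(PPh3)4 (5 mol %), morpholine, THF, rt; citric acid wash
Reagents that add atoms: none
Why: Tsuji–Trost deallylation: zerovalent palladium ionises the allyl ester to a π-allyl complex that morpholine captures, which frees the C3 acid under neutral conditions and leaves tert-butyl esters, benzyl ethers and C2 untouched.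

Step 10
Reactants: 17 L-DOPA, (S)-2-amino-3-(3,4-dihydroxyphenyl)propanoic acid
Product: 18 (S)-3-(3,4-dihydroxyphenyl)-2-hydroxypropanoic acid
Conditions: NaNO2, 1 M H2SO4, 0 °C → rt
Reagents that add atoms: water O
Why: Diazotisation of an α-amino acid: the diazonium group is displaced by the neighbouring carboxylate to an α-lactone that water opens, so two inversions give the (S)-hydroxy acid with net retention; cold dilute acid and slow nitrite addition limit attack on the catechol.

Step 11
Reactants: 18 (S)-3-(3,4-dihydroxyphenyl)-2-hydroxypropanoic acid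
Product: 19 methyl (S)-3-(3,4-dihydroxyphenyl)-2-hydroxypropanoate
Conditions: MeOH, H2SO4 (cat.), 50 °C
Reagents that add atoms: methanol CO
Why: Fischer esterification; the α-hydroxy stereocentre is not enolised under acid catalysis.

Step 12
Reactants: 19 methyl (S)-3-(3,4-dihydroxyphenyl)-2-hydroxypropanoate
Product: 20 methyl (S)-3-[3,4-bis(benzyloxy)phenyl]-2-hydroxypropanoate
Conditions: BnBr, K2CO3, acetone, reflux
Reagents that add atoms: benzyl bromide BrCc1ccccc1
Why: Williamson ether synthesis, chemoselective because K2CO3 deprotonates the phenols but not the secondary alcohol; the free hydroxyl is kept for both later esterifications.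

Step 13
Reactants: 16 (2S)-7,8-bis(benzyloxy)-2-[3,4-bis(benzyloxy)phenyl]-1,1-bis(tert-butoxycarbonyl)-1,2-dihydronaphthalene-3-carboxylic acid; 20 methyl (S)-3-[3,4-bis(benzyloxy)phenyl]-2-hydroxypropanoate
Product: 21 1,1-di-tert-butyl 3-{(2S)-3-[3,4-bis(benzyloxy)phenyl]-1-methoxy-1-oxopropan-2-yl} (2S)-7,8-bis(benzyloxy)-2-[3,4-bis(benzyloxy)phenyl]-1,2-dihydronaphthalene-1,1,3-tricarboxylate
Conditions: DIC, DMAP (cat.), CH2Cl2, 0 °C → rt
Reagents that add atoms: none
Why: Steglich esterification: the carbodiimide activates the C3 acid and DMAP transfers the acyl group to the hydroxyl of 20, so the lactate carbon keeps its (S) configuration; C1 is quaternary at this stage, so no ring stereocentre is exposed to the basic catalyst.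

Step 14
Reactants: 21 1,1-di-tert-butyl 3-{(2S)-3-[3,4-bis(benzyloxy)phenyl]-1-methoxy-1-oxopropan-2-yl} (2S)-7,8-bis(benzyloxy)-2-[3,4-bis(benzyloxy)phenyl]-1,2-dihydronaphthalene-1,1,3-tricarboxylate
Product: 23 (1S,2S)-7,8-bis(benzyloxy)-2-[3,4-bis(benzyloxy)phenyl]-3-({(2S)-3-[3,4-bis(benzyloxy)phenyl]-1-methoxy-1-oxopropan-2-yl}oxycarbonyl)-1,2-dihydronaphthalene-1-carboxylic acid (1,2-cis), via malonic diacid 22 (not isolated)
Conditions: TFA, CH2Cl2, 0 °C; evaporate; then 2,4,6-collidine, MeCN, 50 °C
Reagents that add atoms: none
Why: Acidolysis of both tert-butyl esters gives diacid 22, which decarboxylates through the cyclic transition state of malonic acids to an exocyclic enediol at C1; the C2 aryl group is pseudo-axial to avoid the C3 ester, so the proton from the bulky collidinium ion should enter C1 from the opposite face and leave the carboxyl cis to the aryl group, as known for the decarboxylation of 2-arylcycloalkane-1,1-dicarboxylic acids. The product is held as its carboxylate, which resists enolisation.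

Step 15
Reactants: 23 (1S,2S)-7,8-bis(benzyloxy)-2-[3,4-bis(benzyloxy)phenyl]-3-({(2S)-3-[3,4-bis(benzyloxy)phenyl]-1-methoxy-1-oxopropan-2-yl}oxycarbonyl)-1,2-dihydronaphthalene-1-carboxylic acid; 20 methyl (S)-3-[3,4-bis(benzyloxy)phenyl]-2-hydroxypropanoate
Product: 24 1-{(2R)-3-[3,4-bis(benzyloxy)phenyl]-1-methoxy-1-oxopropan-2-yl} 3-{(2S)-3-[3,4-bis(benzyloxy)phenyl]-1-methoxy-1-oxopropan-2-yl} (1S,2S)-7,8-bis(benzyloxy)-2-[3,4-bis(benzyloxy)phenyl]-1,2-dihydronaphthalene-1,3-dicarboxylate (octabenzyl ether of the target)
Conditions: PPh3, DIAD, THF, 0 °C → rt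
Reagents that add atoms: none
Why: Mitsunobu esterification: the hydroxyl of 20 becomes an oxyphosphonium leaving group and the carboxylate of 23 displaces it by SN2 with inversion, which gives the (R)-lactate ester; the acid is never activated as an acylating agent, so the labile C1 centre cannot epimerise through a ketene or enol.

Step 16
Reactants: 24 octabenzyl ether of the target
Product: 25 CNP0237075.1, 1-[(2R)-3-(3,4-dihydroxyphenyl)-1-methoxy-1-oxopropan-2-yl] 3-[(2S)-3-(3,4-dihydroxyphenyl)-1-methoxy-1-oxopropan-2-yl] (1S,2S)-2-(3,4-dihydroxyphenyl)-7,8-dihydroxy-1,2-dihydronaphthalene-1,3-dicarboxylate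
Conditions: BCl3, pentamethylbenzene, CH2Cl2, −78 °C; then MeOH; work-up under argon
Reagents that add atoms: none
Why: Lewis-acid debenzylation: BCl3 coordinates each aryl benzyl ether and the benzyl cation is passed to pentamethylbenzene (Friedel–Crafts trapping), which prevents C-benzylation of the catechols; at −78 °C the esters, the C3=C4 bond and C1 should be untouched, whereas hydrogenolysis would endanger the styrene-type double bond.

## Compound list

1 | 2-bromo-3-hydroxy-4-methoxybenzaldehyde (2-bromoisovanillin) | COc1ccc(C=O)c(Br)c1O | starting material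
2 | 2-bromo-3,4-dihydroxybenzaldehyde | O=Cc1ccc(O)c(O)c1Br | intermediate
3 | 3,4-bis(benzyloxy)-2-bromobenzaldehyde | O=Cc1ccc(OCc2ccccc2)c(OCc2ccccc2)c1Br | intermediate
4 | 3,4-bis(benzyloxy)-2-bromobenzoic acid | OC(=O)c1ccc(OCc2ccccc2)c(OCc2ccccc2)c1Br | intermediate
5 | di-tert-butyl malonate | CC(C)(C)OC(=O)CC(=O)OC(C)(C)C | starting material
6 | 3,4-bis(benzyloxy)-2-[bis(tert-butoxycarbonyl)methyl]benzoic acid | OC(=O)c1ccc(OCc2ccccc2)c(OCc2ccccc2)c1C(C(=O)OC(C)(C)C)C(=O)OC(C)(C)C | intermediate
7 | monoallyl malonate (3-(allyloxy)-3-oxopropanoic acid) | C=CCOC(=O)CC(=O)O | starting material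
8 | 1-{3,4-bis(benzyloxy)-2-[bis(tert-butoxycarbonyl)methyl]benzoyl}imidazole (acyl imidazolide) | O=C(c1ccc(OCc2ccccc2)c(OCc2ccccc2)c1C(C(=O)OC(C)(C)C)C(=O)OC(C)(C)C)n1ccnc1 | intermediate
9 | allyl 3-{3,4-bis(benzyloxy)-2-[bis(tert-butoxycarbonyl)methyl]phenyl}-3-oxopropanoate | C=CCOC(=O)CC(=O)c1ccc(OCc2ccccc2)c(OCc2ccccc2)c1C(C(=O)OC(C)(C)C)C(=O)OC(C)(C)C | intermediate
10 | 3,4-bis(benzyloxy)benzaldehyde | O=Cc1ccc(OCc2ccccc2)c(OCc2ccccc2)c1 | starting material
11 | allyl 2-{3,4-bis(benzyloxy)-2-[bis(tert-butoxycarbonyl)methyl]benzoyl}-3-[3,4-bis(benzyloxy)phenyl]prop-2-enoate (E/Z mixture) | C=CCOC(=O)C(=Cc1ccc(OCc2ccccc2)c(OCc2ccccc2)c1)C(=O)c1ccc(OCc2ccccc2)c(OCc2ccccc2)c1C(C(=O)OC(C)(C)C)C(=O)OC(C)(C)C | intermediate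
12 | 3-allyl 1,1-di-tert-butyl (2S)-7,8-bis(benzyloxy)-2-[3,4-bis(benzyloxy)phenyl]-4-hydroxy-1,2-dihydronaphthalene-1,1,3-tricarboxylate (4-tetralone enol) | C=CCOC(=O)C1=C(O)c2ccc(OCc3ccccc3)c(OCc3ccccc3)c2C(C(=O)OC(C)(C)C)(C(=O)OC(C)(C)C)[C@H]1c1ccc(OCc2ccccc2)c(OCc2ccccc2)c1 | intermediate
13 | 3-allyl 1,1-di-tert-butyl (2R)-7,8-bis(benzyloxy)-2-[3,4-bis(benzyloxy)phenyl]-4-hydroxy-1,2,3,4-tetrahydronaphthalene-1,1,3-tricarboxylate (C3/C4 diastereomers) | C=CCOC(=O)C1C(O)c2ccc(OCc3ccccc3)c(OCc3ccccc3)c2C(C(=O)OC(C)(C)C)(C(=O)OC(C)(C)C)[C@H]1c1ccc(OCc2ccccc2)c(OCc2ccccc2)c1 | intermediate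
14 | C4 methanesulfonate of 13 | C=CCOC(=O)C1C(OS(C)(=O)=O)c2ccc(OCc3ccccc3)c(OCc3ccccc3)c2C(C(=O)OC(C)(C)C)(C(=O)OC(C)(C)C)[C@H]1c1ccc(OCc2ccccc2)c(OCc2ccccc2)c1 | intermediate
15 | 3-allyl 1,1-di-tert-butyl (2S)-7,8-bis(benzyloxy)-2-[3,4-bis(benzyloxy)phenyl]-1,2-dihydronaphthalene-1,1,3-tricarboxylate | C=CCOC(=O)C1=Cc2ccc(OCc3ccccc3)c(OCc3ccccc3)c2C(C(=O)OC(C)(C)C)(C(=O)OC(C)(C)C)[C@H]1c1ccc(OCc2ccccc2)c(OCc2ccccc2)c1 | intermediate
16 | (2S)-7,8-bis(benzyloxy)-2-[3,4-bis(benzyloxy)phenyl]-1,1-bis(tert-butoxycarbonyl)-1,2-dihydronaphthalene-3-carboxylic acid | OC(=O)C1=Cc2ccc(OCc3ccccc3)c(OCc3ccccc3)c2C(C(=O)OC(C)(C)C)(C(=O)OC(C)(C)C)[C@H]1c1ccc(OCc2ccccc2)c(OCc2ccccc2)c1 | intermediate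
17 | L-DOPA, (S)-2-amino-3-(3,4-dihydroxyphenyl)propanoic acid | N[C@@H](Cc1ccc(O)c(O)c1)C(=O)O | starting material
18 | (S)-3-(3,4-dihydroxyphenyl)-2-hydroxypropanoic acid | O[C@@H](Cc1ccc(O)c(O)c1)C(=O)O | intermediate
19 | methyl (S)-3-(3,4-dihydroxyphenyl)-2-hydroxypropanoate | O[C@@H](Cc1ccc(O)c(O)c1)C(=O)OC | intermediate
20 | methyl (S)-3-[3,4-bis(benzyloxy)phenyl]-2-hydroxypropanoate | O[C@@H](Cc1ccc(OCc2ccccc2)c(OCc2ccccc2)c1)C(=O)OC | intermediate
21 | C3 (S)-lactate ester with di-tert-butyl malonate at C1 (name as in step 13) | COC(=O)[C@H](Cc1ccc(OCc2ccccc2)c(OCc2ccccc2)c1)OC(=O)C1=Cc2ccc(OCc3ccccc3)c(OCc3ccccc3)c2C(C(=O)OC(C)(C)C)(C(=O)OC(C)(C)C)[C@H]1c1ccc(OCc2ccccc2)c(OCc2ccccc2)c1 | intermediate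
22 | the 1,1-dicarboxylic acid corresponding to 21 (malonic diacid) | COC(=O)[C@H](Cc1ccc(OCc2ccccc2)c(OCc2ccccc2)c1)OC(=O)C1=Cc2ccc(OCc3ccccc3)c(OCc3ccccc3)c2C(C(=O)O)(C(=O)O)[C@H]1c1ccc(OCc2ccccc2)c(OCc2ccccc2)c1 | intermediate
23 | (1S,2S)-configured 1,2-cis C1 carboxylic acid with the C3 (S)-lactate ester (name as in step 14) | COC(=O)[C@H](Cc1ccc(OCc2ccccc2)c(OCc2ccccc2)c1)OC(=O)C1=Cc2ccc(OCc3ccccc3)c(OCc3ccccc3)c2[C@@H](C(=O)O)[C@H]1c1ccc(OCc2ccccc2)c(OCc2ccccc2)c1 | intermediate
24 | octabenzyl ether of the target (name as in step 15) | COC(=O)[C@H](Cc1ccc(OCc2ccccc2)c(OCc2ccccc2)c1)OC(=O)C1=Cc2ccc(OCc3ccccc3)c(OCc3ccccc3)c2[C@@H](C(=O)O[C@H](Cc2ccc(OCc3ccccc3)c(OCc3ccccc3)c2)C(=O)OC)[C@H]1c1ccc(OCc2ccccc2)c(OCc2ccccc2)c1 | intermediate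
25 | CNP0237075.1 (name as in step 16) | COC(=O)[C@H](Cc1ccc(O)c(O)c1)OC(=O)C1=Cc2ccc(O)c(O)c2[C@@H](C(=O)O[C@H](Cc2ccc(O)c(O)c2)C(=O)OC)[C@H]1c1ccc(O)c(O)c1 | target

## Step count and least certain steps

Total step count: 16. Longest linear sequence: 13 steps (steps 1–9 and 13–16, from 1). The side-chain alcohol 20 takes 3 steps (10–12) from 17 and is used twice.

**Step 6 (key step, proposed new method).**
- What may go wrong: a racemic background closure promoted by piperidine or acetate may compete with the squaramide pathway and lower the enantiomeric purity. Deprotonation of the twisted, hindered di-tert-butyl arylmalonate next to O8 may be slow, so that a second molecule of 9 adds to 11 intermolecularly. Retro-Michael opening may erode C2.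
- Fallback (known chemistry, from 9 and 10, back at 12): 9 and 10 are condensed with piperidine and acetic acid in toluene with azeotropic removal of water, and 11 is isolated. 11 is closed with a catalytic amount of K2CO3 or DBU in MeCN, an ordinary base-mediated intramolecular Michael addition of a malonate, to the racemic tetralone enol F1. The enantiomers are separated by preparative chromatography on a chiral stationary phase, which gives 12. The unwanted (2R) enantiomer F2 is returned to F1 by the same base through retro-Michael and Michael equilibration and is resolved again.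

**Step 14.**
- What may go wrong: facial discrimination in the protonation of the enediol may be insufficient, or C1 may epimerise after decarboxylation towards the trans acid.

**Step 4.**
- What may go wrong: copper insertion and coupling may be slow at a bromide flanked by two ortho groups with a bulky malonate, and protodebromination may take over.
- Fallback (from 3, back at 6): aldehyde 3 is coupled with 5 under palladium catalysis (Pd(dba)2, P(t-Bu)3, K3PO4, toluene, 70 °C). Here a zerovalent palladium complex of a bulky phosphine inserts into the C–Br bond without a directing group, and the product is the aryl malonate aldehyde F3. F3 is oxidised under the conditions of step 3 to 6.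

**Step 7.**
- What may go wrong: the fully enolised, hindered β-ketoester may take up hydride slowly, and the basic medium may allow retro-Michael opening and loss of the C2 configuration.
- Fallback (from 12, back at 16; steps 8 and 9 are then not needed): the enol is trapped with Tf2O and i-Pr2NEt in CH2Cl2 at −78 °C as the enol triflate F4. Pd(OAc)2, PPh3, HCO2H and Et3N in DMF at 60 °C then reduce the vinyl triflate to the C4–H enoate with formate and cleave the allyl ester in the same operation, which gives 16.

**Step 15.**
- What may go wrong: the activated lactate may undergo β-elimination to the cinnamate, or the hindered carboxylate may displace slowly, so that part of the ester forms with retention through an acyloxyphosphonium path.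
- Fallback (from 20 and 23, back at 24): 20 is converted with Tf2O and 2,6-lutidine in CH2Cl2 at −78 °C into the (S)-triflate F5. The cesium carboxylate of 23 (0.5 equivalent of Cs2CO3, MeCN, −20 °C → 0 °C) is alkylated with F5 by SN2 displacement with inversion. The weak carboxylate base does not endanger C1.

## Further compounds

F1 | step 6 | racemic 3-allyl 1,1-di-tert-butyl 7,8-bis(benzyloxy)-2-[3,4-bis(benzyloxy)phenyl]-4-hydroxy-1,2-dihydronaphthalene-1,1,3-tricarboxylate | C=CCOC(=O)C1=C(O)c2ccc(OCc3ccccc3)c(OCc3ccccc3)c2C(C(=O)OC(C)(C)C)(C(=O)OC(C)(C)C)C1c1ccc(OCc2ccccc2)c(OCc2ccccc2)c1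
F2 | step 6 | (2R) enantiomer of 12 | C=CCOC(=O)C1=C(O)c2ccc(OCc3ccccc3)c(OCc3ccccc3)c2C(C(=O)OC(C)(C)C)(C(=O)OC(C)(C)C)[C@@H]1c1ccc(OCc2ccccc2)c(OCc2ccccc2)c1
F3 | step 4 | di-tert-butyl 2-[2,3-bis(benzyloxy)-6-formylphenyl]propanedioate | O=Cc1ccc(OCc2ccccc2)c(OCc2ccccc2)c1C(C(=O)OC(C)(C)C)C(=O)OC(C)(C)C
F4 | step 7 | C4 enol trifluoromethanesulfonate of 12 | C=CCOC(=O)C1=C(OS(=O)(=O)C(F)(F)F)c2ccc(OCc3ccccc3)c(OCc3ccccc3)c2C(C(=O)OC(C)(C)C)(C(=O)OC(C)(C)C)[C@H]1c1ccc(OCc2ccccc2)c(OCc2ccccc2)c1
F5 | step 15 | methyl (S)-3-[3,4-bis(benzyloxy)phenyl]-2-{[(trifluoromethyl)sulfonyl]oxy}propanoate | COC(=O)[C@H](Cc1ccc(OCc2ccccc2)c(OCc2ccccc2)c1)OS(=O)(=O)C(F)(F)F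
A1 | alternative 1 | 4-(benzyloxy)-7-oxobicyclo[4.2.0]octa-1,3,5-trien-5-yl (2Z)-3-[3,4-bis(benzyloxy)phenyl]prop-2-enoate (benzocyclobutenone with the cinnamate on O8) | O=C1Cc2ccc(OCc3ccccc3)c(OC(=O)/C=C\c3ccc(OCc4ccccc4)c(OCc4ccccc4)c3)c12
A2 | alternative 1 | tricyclic C3 ketone with the C1–O8 lactone, (1S,2S), C1 and C2 cis | O=C1Cc2ccc(OCc3ccccc3)c3OC(=O)[C@H](c23)[C@H]1c1ccc(OCc2ccccc2)c(OCc2ccccc2)c1
A3 | alternative 2 | 2,2,2-trichloroethyl aryldiazoacetate at C8a with the (E)-enoate bearing the C3 (S)-lactate ester and the C2 arylmethyl group, all phenols as tert-butyldimethylsilyl ethers | COC(=O)[C@H](Cc1ccc(O[Si](C)(C)C(C)(C)C)c(O[Si](C)(C)C(C)(C)C)c1)OC(=O)/C(Cc1ccc(O[Si](C)(C)C(C)(C)C)c(O[Si](C)(C)C(C)(C)C)c1)=C/c1ccc(O[Si](C)(C)C(C)(C)C)c(O[Si](C)(C)C(C)(C)C)c1C(=[N+]=[N-])C(=O)OCC(Cl)(Cl)Cl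
A4 | alternative 2 | silyl-protected (1S,2S) core with the C1 trichloroethyl ester and the C3 (S)-lactate ester | COC(=O)[C@H](Cc1ccc(O[Si](C)(C)C(C)(C)C)c(O[Si](C)(C)C(C)(C)C)c1)OC(=O)C1=Cc2ccc(O[Si](C)(C)C(C)(C)C)c(O[Si](C)(C)C(C)(C)C)c2[C@@H](C(=O)OCC(Cl)(Cl)Cl)[C@H]1c1ccc(O[Si](C)(C)C(C)(C)C)c(O[Si](C)(C)C(C)(C)C)c1
A5 | alternative 3 | tert-butyl 2-[2,3-bis(benzyloxy)-6-(4,4,5,5-tetramethyl-1,3,2-dioxaborolan-2-yl)phenyl]-3-[3,4-bis(benzyloxy)phenyl]prop-2-enoate (alkene geometry left open) | CC(C)(C)OC(=O)C(=Cc1ccc(OCc2ccccc2)c(OCc2ccccc2)c1)c1c(B2OC(C)(C)C(C)(C)O2)ccc(OCc2ccccc2)c1OCc1ccccc1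
A6 | alternative 3 | (2S)-3-[3,4-bis(benzyloxy)phenyl]-1-methoxy-1-oxopropan-2-yl prop-2-ynoate | COC(=O)[C@H](Cc1ccc(OCc2ccccc2)c(OCc2ccccc2)c1)OC(=O)C#C
A7 | alternative 3 | benzyl-protected (1S,2S) core with the C1 tert-butyl ester and the C3 (S)-lactate ester | COC(=O)[C@H](Cc1ccc(OCc2ccccc2)c(OCc2ccccc2)c1)OC(=O)C1=Cc2ccc(OCc3ccccc3)c(OCc3ccccc3)c2[C@@H](C(=O)OC(C)(C)C)[C@H]1c1ccc(OCc2ccccc2)c(OCc2ccccc2)c1
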